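## Retrosynthetic overview
1. Target acid ⇒ primary alcohol (TBDPS-protected CH2CH2OH). The only ring, the 1,2-dioxane, is formed in Step 16 by acid-promoted SN1 peroxyketalization. The C3 hydroperoxide traps the tertiary allyl cation generated from a tertiary allylic alcohol at C6 (6-exo). This is the bold step: it sets the quaternary peroxy centre and has to retain the E-trisubstituted olefin.
2. C3-OOH ⇐ H2O2 SN2 with inversion on the C3 mesylate. The tertiary allylic alcohol ⇐ (E)-alkenyllithium, made by syn-carbometalation of a terminal alkyne, added to the C6 ethyl ketone.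
3. The ketone with C3/C4 anti ⇐ Et-cuprate addition to a γ-silyloxy enone ⇐ proline α-aminoxylation/HWE of 4-silyloxybutanal.
4. The alkyne carrying C(e) and the E-olefin ⇐ Johnson–Claisen of (R,E)-hept-4-en-3-ol ⇐ Et2Zn addition to (E)-pent-2-enal.

**Assumptions (one line each)**
- L-proline/PhNO gives the (R)-α-aminoxy aldehyde; use D-proline if the opposite enantiomer results.
- Step 16 gives the C6 epimers in roughly 2:1 dr, and they are separable.
- Cu-mediated carbomagnesiation places Et at the internal alkyne carbon (syn addition).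

## Route

**Step 1**
Reactants: 1 butane-1,4-diol
Product: 2 4-(TBDPSO)butan-1-ol
Conditions: NaH (1.0 equiv), THF, 0 °C; then TBDPSCl; 0 °C to rt
Reagents that add atoms: TBDPSCl, CC(C)(C)[Si](Cl)(c1ccccc1)c1ccccc1
Why: Mono-alkoxide formation followed by silylation (Williamson-type silyl protection) gives mono-protection of a symmetric diol; no stereocentre is formed.

**Step 2**
Reactants: 2
Product: 3 4-(TBDPSO)butanal
Conditions: DMP, NaHCO3, CH2Cl2, rt
Reagents that add atoms: none
Why: Dess–Martin oxidation of a primary alcohol stops at the aldehyde; no stereocentre is formed.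

**Step 3**
Reactants: 3 and 4 dimethyl (2-oxobutyl)phosphonate
Product: 5 (E,6R)-8-(TBDPSO)-6-(phenylaminooxy)oct-4-en-3-one
Conditions: (i) PhNO, L-proline (20 mol%), MeCN, −20 °C; (ii) 4, LiCl, DBU, 0 °C (one pot)
Reagents that add atoms: nitrosobenzene, O=Nc1ccccc1
Why: Proline enamine O-selective α-aminoxylation sets C3 as (R), and in-situ Horner–Wadsworth–Emmons olefination of the labile α-aminoxy aldehyde gives the E-enone without epimerization.

**Step 4**
Reactants: 5
Product: 6 (E,6R)-8-(TBDPSO)-6-hydroxyoct-4-en-3-one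
Conditions: CuSO4·5H2O (cat.), MeOH, rt
Reagents that add atoms: none
Why: Cu(II)-mediated N–O heterolysis converts the anilinooxy group to the free γ-hydroxy enone; C3 is untouched.

**Step 5**
Reactants: 6
Product: 7 (E,6R)-6-(TBSO)-8-(TBDPSO)oct-4-en-3-one
Conditions: TBSOTf, 2,6-lutidine, CH2Cl2, −78 °C
Reagents that add atoms: TBSOTf, CC(C)(C)[Si](C)(C)OS(=O)(=O)C(F)(F)F
Why: Silylation under non-basic conditions avoids γ-deprotonation and olefin isomerization of the enone.

**Step 6**
Reactants: 7
Product: 8 (5S,6R)-5-ethyl-6-(TBSO)-8-(TBDPSO)octan-3-one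
Conditions: EtMgBr (3 equiv), CuBr·SMe2 (1.5 equiv), TMSCl, THF, −78 °C
Reagents that add atoms: EtMgBr, CC[Mg]Br
Why: Yamamoto-type conjugate addition to a γ-alkoxy enone is Felkin–Anh controlled: OTBS sits perpendicular and the cuprate attacks anti to it, so C4 becomes (S) and C3/C4 are anti (the ring substituents become cis after the later C3 inversion).

**Step 7**
Reactants: 9 (E)-pent-2-enal
Product: 10 (R,E)-hept-4-en-3-ol
Conditions: Et2Zn, (+)-DAIB (5 mol%), toluene/hexane, 0 °C
Reagents that add atoms: diethylzinc, CC[Zn]CC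
Why: Noyori amino-alcohol-catalysed enantioselective 1,2-addition of Et2Zn to an enal sets the carbinol as (R).

**Step 8**
Reactants: 10
Product: 11 ethyl (R,E)-3-ethylhept-4-enoate
Conditions: CH3C(OEt)3, EtCO2H (cat.), xylene, 140 °C
Reagents that add atoms: triethyl orthoacetate, CCOC(C)(OCC)OCC
Why: Johnson–Claisen [3,3] rearrangement through a chair TS with both Et groups equatorial transfers chirality from the (R)-carbinol to give C(e) as (R) and delivers the E-olefin.

**Step 9**
Reactants: 11
Product: 12 (R,E)-3-ethylhept-4-enal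
Conditions: DIBAL-H, CH2Cl2, −78 °C
Reagents that add atoms: none
Why: DIBAL reduction of an ester at low temperature stops at the aldehyde; C(e) is β to the carbonyl and cannot epimerize.

**Step 10**
Reactants: 12
Product: 13 (R,E)-4-ethyloct-5-en-1-yne
Conditions: Bestmann–Ohira reagent, K2CO3, MeOH, 0 °C to rt
Reagents that add atoms: dimethyl (1-diazo-2-oxopropyl)phosphonate, CC(=O)C(=[N+]=[N-])P(=O)(OC)OC
Why: Seyferth–Gilbert/Ohira–Bestmann one-carbon homologation converts the aldehyde carbon to the internal alkyne carbon g and adds the terminal carbon h.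

**Step 11**
Reactants: 13
Product: 14 (1E,4R,5E)-2,4-diethyl-1-iodoocta-1,5-diene
Conditions: EtMgBr (2.5 equiv), CuBr·SMe2 (1.2 equiv), THF/Et2O, −30 °C, 3 h; then I2, −78 °C
Reagents that add atoms: EtMgBr, CC[Mg]Br; iodine, II
Why: Normant syn-carbocupration puts Et on the internal carbon g and Cu on the terminal carbon h, and iodination then gives I cis to Et, so the f-chain is trans to I (the E-geometry needed for the g=h olefin).

**Step 12**
Reactants: 14 and 8
Product: 15 tertiary allylic alcohol (C6 epimeric mixture)
Conditions: t-BuLi (2.0 equiv), Et2O, −78 °C; CeCl3, THF; then 8, −78 °C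
Reagents that add atoms: none
Why: Halogen–lithium exchange proceeds with retention, and the organocerium adds 1,2 to the hindered enolizable ketone (Luche/Imamoto-type addition); C6 is deliberately left unset because the next-but-three step funnels both epimers through one cation.

**Step 13**
Reactants: 15
Product: 16 C3 secondary alcohol (diol; TBDPS primary ether retained)
Conditions: HF·pyridine, pyridine/THF, 0 °C to rt
Reagents that add atoms: none
Why: A secondary TBS ether is cleaved selectively in the presence of a primary TBDPS ether and the tertiary allylic alcohol (buffered fluoride desilylation).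

**Step 14**
Reactants: 16
Product: 17 C3 mesylate (R)
Conditions: MsCl, Et3N, CH2Cl2, −40 °C; use crude immediately
Reagents that add atoms: MsCl, CS(=O)(=O)Cl
Why: Only the secondary alcohol is mesylated; the hindered tertiary allylic alcohol does not react at −40 °C.

**Step 15**
Reactants: 17
Product: 18 C3 hydroperoxide (S)
Conditions: 50% aq. H2O2 (20 equiv), LiOH·H2O (2 equiv), THF/MeOH, 0 °C to rt
Reagents that add atoms: hydrogen peroxide, OO
Why: α-Effect HOO⁻ displaces the mesylate by SN2 (Dussault/Williams hydroperoxide alkylation) with clean inversion, converting (3R) to (3S).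

**Step 16 (key step)**
Reactants: 18
Product: 19 TBDPS-protected 1,2-dioxane, with C6 (R) as the major epimer
Conditions: CSA (10 mol%), CH2Cl2, −10 °C, 2 h; separate C6 epimers by HPLC
Reagents that add atoms: none
Why: Proposed new method: ionization of the tertiary allylic alcohol gives a 1,1,3,3-tetraalkyl allyl cation that is trapped intramolecularly by the C3-OOH at C6 (6-exo), in a chair-like TS with C4-Et equatorial and the C3 chain axial; collapse is faster than allyl-cation rotation, so the g=h olefin stays E; the closest known reaction types are acid-catalysed SN1 peroxidation of tertiary allylic alcohols and Dussault-type hydroperoxide trapping of carbocations.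

**Step 17**
Reactants: 19
Product: 20 primary alcohol
Conditions: TBAF, AcOH (1:1), THF, 0 °C to rt
Reagents that add atoms: none
Why: Buffered fluoride removes TBDPS while the dialkyl peroxide and both olefins survive.

**Step 18**
Reactants: 20
Product: 21 Plakortide N
Conditions: TEMPO (20 mol%), PhI(OAc)2 (2.5 equiv), MeCN/H2O 1:1, rt
Reagents that add atoms: water, O
Why: TEMPO/BAIB oxidizes the primary alcohol through its hydrate directly to the carboxylic acid under near-neutral conditions, which avoids isolating the β-peroxy aldehyde that could undergo retro-oxa-Michael elimination; the peroxide and olefins are untouched.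

## Compound list
1 | butane-1,4-diol | OCCCCO | starting material
2 | 4-(TBDPSO)butan-1-ol | OCCCCO[Si](c1ccccc1)(c1ccccc1)C(C)(C)C | intermediate
3 | 4-(TBDPSO)butanal | O=CCCCO[Si](c1ccccc1)(c1ccccc1)C(C)(C)C | intermediate
4 | dimethyl (2-oxobutyl)phosphonate | CCC(=O)CP(=O)(OC)OC | starting material
5 | (E,6R)-8-(TBDPSO)-6-(phenylaminooxy)oct-4-en-3-one | CCC(=O)/C=C/[C@@H](CCO[Si](c1ccccc1)(c1ccccc1)C(C)(C)C)ONc1ccccc1 | intermediate
6 | (E,6R)-8-(TBDPSO)-6-hydroxyoct-4-en-3-one | CCC(=O)/C=C/[C@@H](CCO[Si](c1ccccc1)(c1ccccc1)C(C)(C)C)O | intermediate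
7 | (E,6R)-6-(TBSO)-8-(TBDPSO)oct-4-en-3-one | CCC(=O)/C=C/[C@@H](CCO[Si](c1ccccc1)(c1ccccc1)C(C)(C)C)O[Si](C)(C)C(C)(C)C | intermediate
8 | (5S,6R)-5-ethyl-6-(TBSO)-8-(TBDPSO)octan-3-one | CCC(=O)C[C@H](CC)[C@@H](CCO[Si](c1ccccc1)(c1ccccc1)C(C)(C)C)O[Si](C)(C)C(C)(C)C | intermediate
9 | (E)-pent-2-enal | CC/C=C/C=O | starting material
10 | (R,E)-hept-4-en-3-ol | CC[C@@H](O)/C=C/CC | intermediate
11 | ethyl (R,E)-3-ethylhept-4-enoate | CCOC(=O)C[C@@H](CC)/C=C/CC | intermediate
12 | (R,E)-3-ethylhept-4-enal | O=CC[C@@H](CC)/C=C/CC | intermediate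
13 | (R,E)-4-ethyloct-5-en-1-yne | C#CC[C@@H](CC)/C=C/CC | intermediate
14 | (1E,4R,5E)-2,4-diethyl-1-iodoocta-1,5-diene | I/C=C(\CC)C[C@@H](CC)/C=C/CC | intermediate
15 | tertiary allylic alcohol (C3 OTBS, C6 epimers) | CC/C=C/[C@H](CC)C/C(CC)=C/C(O)(CC)C[C@H](CC)[C@@H](CCO[Si](c1ccccc1)(c1ccccc1)C(C)(C)C)O[Si](C)(C)C(C)(C)C | intermediate
16 | C3 free alcohol (diol) | CC/C=C/[C@H](CC)C/C(CC)=C/C(O)(CC)C[C@H](CC)[C@@H](CCO[Si](c1ccccc1)(c1ccccc1)C(C)(C)C)O | intermediate
17 | C3 mesylate (3R) | CC/C=C/[C@H](CC)C/C(CC)=C/C(O)(CC)C[C@H](CC)[C@@H](CCO[Si](c1ccccc1)(c1ccccc1)C(C)(C)C)OS(C)(=O)=O | intermediate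
18 | C3 hydroperoxide (3S) | CC/C=C/[C@H](CC)C/C(CC)=C/C(O)(CC)C[C@H](CC)[C@H](CCO[Si](c1ccccc1)(c1ccccc1)C(C)(C)C)OO | intermediate
19 | TBDPS-protected 1,2-dioxane | CC/C=C/[C@H](CC)C/C(=C/[C@@]2(CC)C[C@H](CC)[C@H](CCO[Si](c3ccccc3)(c3ccccc3)C(C)(C)C)OO2)CC | intermediate
20 | 2-[(3S,4S,6R)-dioxan-3-yl]ethanol analogue | CC/C=C/[C@H](CC)C/C(=C/[C@@]1(CC)C[C@H](CC)[C@H](CCO)OO1)CC | intermediate
21 | Plakortide N | CC/C=C/[C@H](CC)C/C(=C/[C@@]1(CC)C[C@H](CC)[C@H](CC(=O)O)OO1)CC | target

## Totals
- Total steps: 18.
- Longest linear sequence: 13 (Steps 1–6, then 12–18).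

## Three steps most likely to fail
1. **Step 16 (allyl-cation peroxyketalization).** Risks are poor C6 dr (Et and vinyl are similar in size), Hock-type fragmentation, and E/Z erosion of the g=h olefin. Fallback: run the reaction on the C6 ketone (the sequence is re-ordered) so that Step 15 gives the hydroperoxide-cyclized peroxyhemiketal. Convert it to the peroxyketal and add the alkenyl nucleophile (alkenyl-BF3K/BF3 or alkenylalane) to the peroxycarbenium ion, where stereoelectronic axial attack rather than cation sterics sets C6.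
2. **Step 15 (H2O2 SN2 on a hindered secondary mesylate).** Elimination competes, and the C3 mesylate can cyclize onto the γ-tertiary OH to give a THF. Fallback: reverse the bond order. Convert the tertiary allylic alcohol of 17 to the tertiary allylic hydroperoxide (H2O2, acid, via the cation), then close the ring by 6-exo-tet displacement of the C3 mesylate with Cs2CO3, with inversion at C3.
3. **Step 6 (anti-selective cuprate addition to the γ-OTBS enone).** Enones are usually less selective than enoates in this reaction. Fallback: build C3/C4 by Evans Mg-catalysed anti-aldol of N-butanoyl oxazolidinone with 3-(TBDPSO)propanal. Then protect as TBS, remove the auxiliary (LiBH4), convert to the iodide, displace with cyanide, and add EtMgBr, which gives the same ketone 8.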